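## Retrosynthetic overview

1. Feature: in chroman numbering the carbocycle C4a–C5–C6–C7–C8–C8a is a cyclohexa-2,4-dienone whose fully substituted C8 (prenyl and lavandulyl) is bonded to the C7 carbonyl. A dienylketene with a dialkylated diene terminus closes to exactly this pattern and cannot aromatise.
2. Target ⇐ ester cleavage ⇐ dihydropyranone closure (O1–C8a; the side-chain hydroxyl displaces the C8a ethoxy group) ⇐ C4–C4a bond (C4a iodide + syn-aldol-derived aldehyde, Nozaki–Hiyama–Kishi coupling, oxidation).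
3. Dienone 20 ⇐ C7–C8 bond by 6π closure of dienylketene 19 ⇐ 4-alkenyl-3-silyloxycyclobutenone 18 ⇐ [2+2] of vinylketene 17 with siloxyalkyne 16.
4. 17 ⇐ 3-ethoxy-4,4-dialkylcyclobutenone 8 ⇐ lavandulyl(prenyl)ketene + ethoxyacetylene; 16 ⇐ Rh-catalysed conjugate alkynylation of benzylidene Meldrum's acid, then ynolate oxidation/silylation.
5. Ring order: cyclobutenones 8 and 18 (transient carriers) → six-membered carbocycle (step 10) → dihydropyranone (step 18).

Key step: step 10

## Remarks on the chemistry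

- Lavandulyl = (2S)-5-methyl-2-(prop-1-en-2-yl)hex-4-en-1-yl; prenyl = 3-methylbut-2-en-1-yl. The lavandulyl stereocentre is never touched; its descriptor changes from R (1, 2) to S (4 onward) only because the CH2X arm drops in CIP priority.
- The C8a oxygen is carried as an ethyl enol ether, because ethoxyacetylene is the commercial ynol ether; it leaves as ethanol in step 18.
- Assumption for step 5: the antipode of the bisphosphine is chosen that gives the configuration drawn for 11.
- Assumption for step 10: the two C8 epimers of the dienone are separable by chromatography.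

## Route

Step 1
Reactants: 1 (R)-lavandulol
Product: 2 (R)-lavandulyl iodide
Conditions: I2, PPh3, imidazole, CH2Cl2, 0 °C → rt
Reagents that add atoms: iodine, II
Why: Appel-type (Garegg–Samuelsson) iodination of the primary alcohol; the β-stereocentre is not involved.

Step 2
Reactants: 3 5-methylhex-4-enoic acid; 2 (R)-lavandulyl iodide
Product: 4 2-lavandulyl-5-methylhex-4-enoic acid (both C2 epimers)
Conditions: LDA (2.2 equiv), THF, −78 → 0 °C; then 2, DMPU, 0 °C → rt; aq. citric acid work-up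
Reagents that add atoms: none
Why: α-alkylation of the carboxylic acid dianion with the primary iodide; the new α-centre is formed as a mixture and is erased when it becomes the ketene carbon in step 4.

Step 3
Reactants: 4 2-lavandulyl-5-methylhex-4-enoic acid
Product: 5 2-lavandulyl-5-methylhex-4-enoyl chloride
Conditions: 1-chloro-N,N,2-trimethylprop-1-en-1-amine (Ghosez's reagent), CH2Cl2, 0 °C → rt; used crude
Reagents that add atoms: 1-chloro-N,N,2-trimethylprop-1-en-1-amine, CC(C)=C(Cl)N(C)C
Why: neutral acid chloride formation with the α-chloroenamine, which avoids free HCl that would add to the trisubstituted and 1,1-disubstituted alkenes.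

Step 4
Reactants: 5 2-lavandulyl-5-methylhex-4-enoyl chloride; 6 ethoxyacetylene
Product: 8 3-ethoxy-4-lavandulyl-4-prenylcyclobut-2-en-1-one (both C4 epimers), via lavandulyl(prenyl)ketene 7 (not isolated)
Conditions: 6 (3 equiv), Et3N, Et2O, rt, slow addition of 5
Reagents that add atoms: none
Why: dehydrochlorination gives the dialkylketene, which undergoes the regioselective ketene–ynol ether [2+2] cycloaddition (ketene carbonyl carbon to the unsubstituted alkyne carbon); excess ynol ether at rt should outrun intramolecular ketene–alkene cycloaddition.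

Step 5
Reactants: 9 5-benzylidene-2,2-dimethyl-1,3-dioxane-4,6-dione; 10 (trimethylsilyl)acetylene
Product: 11 2,2-dimethyl-5-[(1S)-1-phenyl-3-(trimethylsilyl)prop-2-yn-1-yl]-1,3-dioxane-4,6-dione
Conditions: Rh(acac)(C2H4)2 (cat.), 3,5-xylyl-MeO-BIPHEP (cat., antipode giving 11), 1,4-dioxane/H2O, rt
Reagents that add atoms: none
Why: Rh-catalysed enantioselective conjugate alkynylation of an arylidene Meldrum's acid with a silylacetylene; the chiral bisphosphine–Rh alkynyl species selects the face of the acceptor and so sets the benzylic stereocentre.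

Step 6
Reactants: 11 Meldrum's acid adduct
Product: 13 (3R)-3-phenylpent-4-ynoic acid, via silylalkynyl acid 12 (not isolated)
Conditions: pyridine/H2O (10:1), 95 °C; then K2CO3, MeOH, rt; aq. citric acid work-up
Reagents that add atoms: water, O
Why: hydrolytic opening of the Meldrum's acid ring and decarboxylation of the malonic acid, then protodesilylation of the alkynylsilane; the stereocentre is β to the carboxyl and is not enolisable.

Step 7
Reactants: 13 (3R)-3-phenylpent-4-ynoic acid
Product: 14 tert-butyl (3R)-3-phenylpent-4-ynoate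
Conditions: Boc2O, DMAP (cat.), t-BuOH, 35 °C
Reagents that add atoms: di-tert-butyl dicarbonate, CC(C)(C)OC(=O)OC(=O)OC(C)(C)C; tert-butanol, CC(C)(C)O
Why: DMAP-catalysed tert-butyl esterification through the mixed carbonic anhydride; the hindered ester is chosen to resist the nucleophilic peroxide and amide base of step 8.

Step 8
Reactants: 14 tert-butyl (3R)-3-phenylpent-4-ynoate
Product: 16 tert-butyl (3S)-3-phenyl-5-[(triisopropylsilyl)oxy]pent-4-ynoate, via lithium ynolate 15 (not isolated)
Conditions: LiHMDS (2.1 equiv), THF, −78 °C; t-BuOOH (as t-BuOOLi), −78 → 0 °C; TIPSOTf, −78 → 0 °C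
Reagents that add atoms: tert-butyl hydroperoxide, CC(C)(C)OO; triisopropylsilyl trifluoromethanesulfonate, CC(C)[Si](C(C)C)(C(C)C)OS(=O)(=O)C(F)(F)F
Why: oxidation of the lithium acetylide with lithium tert-butyl peroxide gives the ynolate, which is O-silylated by the bulky silyl triflate (Julia-type siloxyalkyne synthesis); the descriptor changes to S only by CIP priority.

Step 9
Reactants: 8 3-ethoxy-4-lavandulyl-4-prenylcyclobut-2-en-1-one; 16 siloxyalkyne
Product: 18 tert-butyl (3S)-3-{3-[1-ethoxy-2-lavandulyl-2-prenylethenyl]-4-oxo-2-[(triisopropylsilyl)oxy]cyclobut-1-en-1-yl}-3-phenylpropanoate (both ring epimers and both enol ether geometries), via vinylketene 17 (not isolated)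
Conditions: 16 (1.5 equiv), hν (300 nm lamps, quartz), degassed CH2Cl2, 0–15 °C; concentrated cold, filtered through deactivated silica
Reagents that add atoms: none
Why: photochemical 4π ring opening of the cyclobutenone gives the vinylketene at low temperature, and its [2+2] cycloaddition with the electron-rich siloxyalkyne is regioselective (ketene carbonyl carbon to the alkyne carbon remote from oxygen), as in the first half of the cyclobutenone–alkyne benzannulation; the product needs heat to react further and should accumulate.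

Step 10
Reactants: 18 4-alkenyl-3-silyloxycyclobutenone
Product: 20 tert-butyl (3S)-3-{(5S)-4-ethoxy-5-lavandulyl-6-oxo-5-prenyl-2-[(triisopropylsilyl)oxy]cyclohexa-1,3-dien-1-yl}-3-phenylpropanoate, via dienylketene 19 (not isolated)
Conditions: PhMe (0.02 M), 80–90 °C, Ar, BHT (cat.); chromatographic separation of the C8 epimers
Reagents that add atoms: none
Why: Thermal conrotatory 4π opening of the strained cyclobutenone gives dienylketene 19, and disrotatory 6π electrocyclisation joins the ketene carbon (C7) to the dialkylated alkene terminus (C8), closing the six-membered carbocycle. The closest known reaction is the second half of the Danheiser benzannulation, the thermal conversion of 4-alkenylcyclobutenones into cyclohexa-2,4-dienones, here stopped at the dienone because C8 bears no hydrogen and cannot tautomerise to a phenol. Ring opening is reversible, so material that opens with the alkenyl group turned outward returns to 18 and re-opens until the geometry that can cyclise is reached. The new stereocentre C8 is fixed by the helical sense of the closure in combination with the enol ether geometry, and only the resident benzylic and lavandulyl stereocentres bias it, so both C8 epimers are expected and the 8S isomer is separated. The step needs periselectivity for the 6π closure over intramolecular ketene–alkene [2+2] and hydrogen shifts, which the cis-dienyl arrangement secures by proximity. The temperature is kept at 80–90 °C so that the C8 prenyl group does not undergo a [3,3] shift.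

Step 11
Reactants: 20 dienone
Product: 21 tert-butyl (3S)-3-{(5S)-4-ethoxy-3-iodo-5-lavandulyl-6-oxo-5-prenyl-2-[(triisopropylsilyl)oxy]cyclohexa-1,3-dien-1-yl}-3-phenylpropanoate
Conditions: NIS (1.05 equiv), NaHCO3, CH2Cl2/MeCN, −30 → 0 °C, dark
Reagents that add atoms: N-iodosuccinimide, O=C1CCC(=O)N1I
Why: electrophilic iodination of the ethyl enol ether at its β-carbon C4a, the only ring carbon that carries hydrogen; an iodonium adduct at the fully substituted C6 cannot lose a proton and should revert, while the C4a adduct loses H+ to restore the dienone.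

Step 12
Reactants: 22 (4S)-4-benzyl-3-propanoyl-1,3-oxazolidin-2-one; 23 acetaldehyde
Product: 24 (4S)-4-benzyl-3-[(2S,3R)-3-hydroxy-2-methylbutanoyl]-1,3-oxazolidin-2-one
Conditions: Bu2BOTf, i-Pr2NEt, CH2Cl2, −78 °C; 23, −78 → 0 °C; pH 7 buffer, MeOH, H2O2
Reagents that add atoms: none
Why: Evans syn-aldol reaction; the Z-boron enolate reacts through a chair transition state on the face away from the benzyl group, which sets both carbinol and α-methyl centres (the future C2 and C3).

Step 13
Reactants: 24 syn-aldol adduct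
Product: 25 (4S)-4-benzyl-3-[(2S,3R)-3-{[tert-butyl(dimethyl)silyl]oxy}-2-methylbutanoyl]-1,3-oxazolidin-2-one
Conditions: TBSOTf, 2,6-lutidine, CH2Cl2, 0 °C
Reagents that add atoms: tert-butyldimethylsilyl trifluoromethanesulfonate, CC(C)(C)[Si](C)(C)OS(=O)(=O)C(F)(F)F
Why: silylation of the secondary alcohol blocks retro-aldol and elimination in the steps that follow.

Step 14
Reactants: 25 silylated imide
Product: 26 (2R,3R)-3-{[tert-butyl(dimethyl)silyl]oxy}-2-methylbutan-1-ol
Conditions: LiBH4, MeOH (1 equiv), THF, 0 °C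
Reagents that add atoms: none
Why: reductive removal of the oxazolidinone auxiliary by borohydride attack at the exocyclic carbonyl; no stereocentre is touched (the C2 descriptor changes by priority only).

Step 15
Reactants: 26 primary alcohol
Product: 27 (2S,3R)-3-{[tert-butyl(dimethyl)silyl]oxy}-2-methylbutanal
Conditions: Dess–Martin periodinane, NaHCO3, CH2Cl2, 0 °C → rt; used at once
Reagents that add atoms: none
Why: buffered Dess–Martin oxidation gives the α-branched aldehyde without epimerisation.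

Step 16
Reactants: 21 C4a iodide; 27 aldehyde
Product: 28 tert-butyl (3S)-3-{(5S)-3-[(2R,3R)-3-{[tert-butyl(dimethyl)silyl]oxy}-1-hydroxy-2-methylbutyl]-4-ethoxy-5-lavandulyl-6-oxo-5-prenyl-2-[(triisopropylsilyl)oxy]cyclohexa-1,3-dien-1-yl}-3-phenylpropanoate (both carbinol epimers)
Conditions: CrCl2 (6 equiv), NiCl2 (2 mol%), 27 (2 equiv), DMSO/THF, rt; pH 7 work-up
Reagents that add atoms: none
Why: Nozaki–Hiyama–Kishi coupling; the Ni-generated alkenylchromium(III) adds to the aldehyde chemoselectively in the presence of the dienone carbonyl, the ester and the silyl ethers, and the new carbinol centre is removed in step 17.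

Step 17
Reactants: 28 allylic alcohol
Product: 29 tert-butyl (3S)-3-{(5S)-3-[(2S,3R)-3-{[tert-butyl(dimethyl)silyl]oxy}-2-methylbutanoyl]-4-ethoxy-5-lavandulyl-6-oxo-5-prenyl-2-[(triisopropylsilyl)oxy]cyclohexa-1,3-dien-1-yl}-3-phenylpropanoate
Conditions: Dess–Martin periodinane, NaHCO3, CH2Cl2, 0 °C
Reagents that add atoms: none
Why: neutral oxidation of the secondary allylic alcohol to the C4 ketone, which makes C8a the β-carbon of an ethoxy-enone for the ring closure.

Step 18
Reactants: 29 C4a acyl dienone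
Product: 31 tert-butyl (3S)-3-[(2R,3S,8S)-5-hydroxy-8-lavandulyl-2,3-dimethyl-4,7-dioxo-8-prenyl-3,4,7,8-tetrahydro-2H-chromen-6-yl]-3-phenylpropanoate, via hydroxy enol 30 (not isolated)
Conditions: HF·pyridine, pyridine, THF, 0 °C → rt
Reagents that add atoms: none
Why: fluoride cleaves the vinylogous silyl ester and the TBS ether, and the freed secondary hydroxyl adds to C8a and expels ethanol (intramolecular vinylogous transesterification, 6-endo); the O1–C8a bond forms with retention at C2, so the syn aldol pattern becomes the cis-2,3-dimethyl ring.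

Step 19
Reactants: 31 tert-butyl ester
Product: 33 (3S)-3-[(2R,3S,8S)-5-hydroxy-8-lavandulyl-2,3-dimethyl-4,7-dioxo-8-prenyl-3,4,7,8-tetrahydro-2H-chromen-6-yl]-3-phenylpropanoic acid (target), via bis(trimethylsilyl) derivative 32 (not isolated)
Conditions: TMSOTf, 2,6-lutidine, CH2Cl2, 0 °C; then pH 5 aqueous buffer
Reagents that add atoms: none
Why: silyl triflate-mediated cleavage of the tert-butyl ester with loss of isobutene under buffered, non-protic conditions that spare the prenyl and isopropenyl groups and the epimerisable cis C3 centre; the work-up hydrolyses the silyl ester and silyl enol ether.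

## Compound list

1 | (R)-lavandulol, (2R)-5-methyl-2-(prop-1-en-2-yl)hex-4-en-1-ol | C=C(C)[C@@H](CC=C(C)C)CO | starting material
2 | (R)-lavandulyl iodide, (3R)-3-(iodomethyl)-2,6-dimethylhepta-1,5-diene | C=C(C)[C@@H](CC=C(C)C)CI | intermediate
3 | 5-methylhex-4-enoic acid | CC(C)=CCCC(=O)O | starting material
4 | 5-methyl-2-[(2S)-5-methyl-2-(prop-1-en-2-yl)hex-4-en-1-yl]hex-4-enoic acid (C2 epimers) | C=C(C)[C@@H](CC=C(C)C)CC(CC=C(C)C)C(=O)O | intermediate
5 | 5-methyl-2-[(2S)-5-methyl-2-(prop-1-en-2-yl)hex-4-en-1-yl]hex-4-enoyl chloride | C=C(C)[C@@H](CC=C(C)C)CC(CC=C(C)C)C(=O)Cl | intermediate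
6 | ethoxyacetylene | C#COCC | starting material
7 | lavandulyl(prenyl)ketene | C=C(C)[C@@H](CC=C(C)C)CC(CC=C(C)C)=C=O | intermediate
8 | 3-ethoxy-4-lavandulyl-4-prenylcyclobut-2-en-1-one (C4 epimers) | C=C(C)[C@@H](CC=C(C)C)CC1(CC=C(C)C)C(=O)C=C1OCC | intermediate
9 | 5-benzylidene-2,2-dimethyl-1,3-dioxane-4,6-dione | CC1(C)OC(=O)C(=Cc2ccccc2)C(=O)O1 | starting material
10 | (trimethylsilyl)acetylene | C#C[Si](C)(C)C | starting material
11 | 2,2-dimethyl-5-[(1S)-1-phenyl-3-(trimethylsilyl)prop-2-yn-1-yl]-1,3-dioxane-4,6-dione | C[Si](C)(C)C#C[C@@H](C1C(=O)OC(C)(C)OC1=O)c2ccccc2 | intermediate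
12 | (3S)-3-phenyl-5-(trimethylsilyl)pent-4-ynoic acid | C[Si](C)(C)C#C[C@@H](CC(=O)O)c1ccccc1 | intermediate
13 | (3R)-3-phenylpent-4-ynoic acid | C#C[C@@H](CC(=O)O)c1ccccc1 | intermediate
14 | tert-butyl (3R)-3-phenylpent-4-ynoate | C#C[C@@H](CC(=O)OC(C)(C)C)c1ccccc1 | intermediate
15 | lithium ynolate of 14, lithium (3S)-5-tert-butoxy-5-oxo-3-phenylpent-1-yn-1-olate | [Li+].[O-]C#C[C@@H](CC(=O)OC(C)(C)C)c1ccccc1 | intermediate
16 | tert-butyl (3S)-3-phenyl-5-[(triisopropylsilyl)oxy]pent-4-ynoate | CC(C)[Si](C(C)C)(C(C)C)OC#C[C@@H](CC(=O)OC(C)(C)C)c1ccccc1 | intermediate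
17 | 3-ethoxy-7-methyl-4-[(2S)-5-methyl-2-(prop-1-en-2-yl)hex-4-en-1-yl]octa-1,3,6-trien-1-one (vinylketene, E/Z) | C=C(C)[C@@H](CC=C(C)C)CC(CC=C(C)C)=C(OCC)C=C=O | intermediate
18 | tert-butyl (3S)-3-{3-[1-ethoxy-2-lavandulyl-2-prenylethenyl]-4-oxo-2-[(triisopropylsilyl)oxy]cyclobut-1-en-1-yl}-3-phenylpropanoate (ring epimers, E/Z) | C=C(C)[C@@H](CC=C(C)C)CC(CC=C(C)C)=C(OCC)C1C(=O)C([C@@H](CC(=O)OC(C)(C)C)c2ccccc2)=C1O[Si](C(C)C)(C(C)C)C(C)C | intermediate
19 | dienylketene: tert-butyl (3S)-4-(oxomethylidene)-3-phenyl-hexa-dienoate core, O=C=C[CH(Ph)CH2CO2tBu]–C(OTIPS)=CH–C(OEt)=C(prenyl)(lavandulyl) | C=C(C)[C@@H](CC=C(C)C)CC(CC=C(C)C)=C(OCC)C=C(O[Si](C(C)C)(C(C)C)C(C)C)C(=C=O)[C@@H](CC(=O)OC(C)(C)C)c1ccccc1 | intermediate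
20 | tert-butyl (3S)-3-{(5S)-4-ethoxy-5-lavandulyl-6-oxo-5-prenyl-2-[(triisopropylsilyl)oxy]cyclohexa-1,3-dien-1-yl}-3-phenylpropanoate (ring C5 = C8 of the target) | C=C(C)[C@@H](CC=C(C)C)C[C@]1(CC=C(C)C)C(=O)C([C@@H](CC(=O)OC(C)(C)C)c2ccccc2)=C(O[Si](C(C)C)(C(C)C)C(C)C)C=C1OCC | intermediate
21 | 3-iodo derivative of 20 (iodine at C4a of the target numbering) | C=C(C)[C@@H](CC=C(C)C)C[C@]1(CC=C(C)C)C(=O)C([C@@H](CC(=O)OC(C)(C)C)c2ccccc2)=C(O[Si](C(C)C)(C(C)C)C(C)C)C(I)=C1OCC | intermediate
22 | (4S)-4-benzyl-3-propanoyl-1,3-oxazolidin-2-one | CCC(=O)N1[C@@H](Cc2ccccc2)COC1=O | starting material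
23 | acetaldehyde | CC=O | starting material
24 | (4S)-4-benzyl-3-[(2S,3R)-3-hydroxy-2-methylbutanoyl]-1,3-oxazolidin-2-one | O[C@H](C)[C@H](C)C(=O)N1[C@@H](Cc2ccccc2)COC1=O | intermediate
25 | (4S)-4-benzyl-3-[(2S,3R)-3-{[tert-butyl(dimethyl)silyl]oxy}-2-methylbutanoyl]-1,3-oxazolidin-2-one | CC(C)(C)[Si](C)(C)O[C@H](C)[C@H](C)C(=O)N1[C@@H](Cc2ccccc2)COC1=O | intermediate
26 | (2R,3R)-3-{[tert-butyl(dimethyl)silyl]oxy}-2-methylbutan-1-ol | CC(C)(C)[Si](C)(C)O[C@H](C)[C@H](C)CO | intermediate
27 | (2S,3R)-3-{[tert-butyl(dimethyl)silyl]oxy}-2-methylbutanal | CC(C)(C)[Si](C)(C)O[C@H](C)[C@H](C)C=O | intermediate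
28 | C4a (1-hydroxy-2-methyl-3-silyloxybutyl) dienone (carbinol epimers; side-chain centres as in 27) | C=C(C)[C@@H](CC=C(C)C)C[C@]1(CC=C(C)C)C(=O)C([C@@H](CC(=O)OC(C)(C)C)c2ccccc2)=C(O[Si](C(C)C)(C(C)C)C(C)C)C(C(O)[C@@H](C)[C@@H](C)O[Si](C)(C)C(C)(C)C)=C1OCC | intermediate
29 | C4a [(2S,3R)-3-silyloxy-2-methylbutanoyl] dienone | C=C(C)[C@@H](CC=C(C)C)C[C@]1(CC=C(C)C)C(=O)C([C@@H](CC(=O)OC(C)(C)C)c2ccccc2)=C(O[Si](C(C)C)(C(C)C)C(C)C)C(C(=O)[C@@H](C)[C@@H](C)O[Si](C)(C)C(C)(C)C)=C1OCC | intermediate
30 | desilylated hydroxy enol of 29 (C5–OH, side-chain OH free, C8a–OEt) | C=C(C)[C@@H](CC=C(C)C)C[C@]1(CC=C(C)C)C(=O)C([C@@H](CC(=O)OC(C)(C)C)c2ccccc2)=C(O)C(C(=O)[C@@H](C)[C@@H](C)O)=C1OCC | intermediate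
31 | tert-butyl (3S)-3-[(2R,3S,8S)-5-hydroxy-8-lavandulyl-2,3-dimethyl-4,7-dioxo-8-prenyl-3,4,7,8-tetrahydro-2H-chromen-6-yl]-3-phenylpropanoate | C=C(C)[C@@H](CC=C(C)C)C[C@]1(CC=C(C)C)C(=O)C([C@@H](CC(=O)OC(C)(C)C)c2ccccc2)=C(O)C2=C1O[C@H](C)[C@H](C)C2=O | intermediate
32 | trimethylsilyl ester and C5 trimethylsilyl enol ether of the target | C=C(C)[C@@H](CC=C(C)C)C[C@]1(CC=C(C)C)C(=O)C([C@@H](CC(=O)O[Si](C)(C)C)c2ccccc2)=C(O[Si](C)(C)C)C2=C1O[C@H](C)[C@H](C)C2=O | intermediate
33 | (3S)-3-[(2R,3S,8S)-5-hydroxy-2,3-dimethyl-8-(3-methylbut-2-en-1-yl)-8-[(2S)-5-methyl-2-(prop-1-en-2-yl)hex-4-en-1-yl]-4,7-dioxo-3,4,7,8-tetrahydro-2H-chromen-6-yl]-3-phenylpropanoic acid | C=C(C)[C@@H](CC=C(C)C)C[C@]1(CC=C(C)C)C(=O)C([C@@H](CC(=O)O)c2ccccc2)=C(O)C2=C1O[C@H](C)[C@H](C)C2=O | target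

## Step count

Total: 19 steps. Longest linear sequence: 11 steps (steps 5–11 and 16–19; the branch through steps 1–4 is equally long).

## Steps most likely to fail

Step 10. The electrocyclisation may close without facial bias, because both helical senses and both enol ether geometries are open to it, so that much of the material ends as the wrong C8 epimer; prolonged heating may also start a [3,3] shift of the C8 prenyl group. The fallback sets out from the unwanted epimer, tert-butyl (3S)-3-{(5R)-4-ethoxy-5-lavandulyl-6-oxo-5-prenyl-2-[(triisopropylsilyl)oxy]cyclohexa-1,3-dien-1-yl}-3-phenylpropanoate F1. It is irradiated at about 350 nm in degassed hexane, which is the known photochemical ring opening of 6,6-disubstituted cyclohexa-2,4-dienones to dienylketenes. This regenerates 19, which recloses in the dark to both epimers, and repeated separation and irradiation should move the material to 20, where the route is rejoined.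

Step 9. The photochemical opening of the vinylogous-ester cyclobutenone may be inefficient, or secondary photoreactions (enone–alkene cycloaddition of 8 with its own prenyl group, photolysis of 18) and intramolecular ketene–alkene cycloaddition may consume the material. The fallback sets out from 8 and makes the same ketene in the dark. Compound 8 is heated in ethanol (sealed tube, about 120 °C), so that the thermally formed vinylketene is trapped as ethyl 3-ethoxy-7-methyl-4-lavandulylocta-3,6-dienoate F2. Potassium trimethylsilanolate in THF gives potassium 3-ethoxy-7-methyl-4-lavandulylocta-3,6-dienoate F3, and oxalyl chloride gives 3-ethoxy-7-methyl-4-lavandulylocta-3,6-dienoyl chloride F4. Triethylamine at 0 °C in the presence of 16 regenerates 17 by dehydrochlorination, and the [2+2] cycloaddition returns to the route at 18.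

Step 11. The iodonium source may attack C6 with loss of the silyl group, or trigger iodocyclisation of a prenyl group onto a carbonyl oxygen, instead of substituting C4a. The fallback sets out from 20 and avoids halogenation and organochromium chemistry.
- Dilute aqueous HCl in THF hydrolyses both enol ethers to tert-butyl (3S)-3-[(5S)-2-hydroxy-5-lavandulyl-4,6-dioxo-5-prenylcyclohex-1-en-1-yl]-3-phenylpropanoate F5.
- LiOH/H2O2 cleavage of 25 gives (2S,3R)-3-{[tert-butyl(dimethyl)silyl]oxy}-2-methylbutanoic acid F6.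
- DCC/DMAP joins F5 and F6 by O-acylation and DMAP-mediated O→C acyl migration to the only methylene between two carbonyls (C4a), giving the C4a-acyl triketone tert-butyl (3S)-3-{(5S)-3-[(2S,3R)-3-{[tert-butyl(dimethyl)silyl]oxy}-2-methylbutanoyl]-2,4-dihydroxy-5-lavandulyl-6-oxo-5-prenylcyclohexa-1,3-dien-1-yl}-3-phenylpropanoate F7.
- HF·pyridine gives the free β-hydroxy ketone tert-butyl (3S)-3-{(5S)-2,4-dihydroxy-3-[(2S,3R)-3-hydroxy-2-methylbutanoyl]-5-lavandulyl-6-oxo-5-prenylcyclohexa-1,3-dien-1-yl}-3-phenylpropanoate F8.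
- Acid-catalysed cyclodehydration (PPTS, benzene, 4 Å sieves) closes the dihydropyranone and returns to the route at 31. The price is a regioisomer closed on the C5 oxygen, which has to be separated.

## Further compounds

F1 | step 10 | tert-butyl (3S)-3-{(5R)-4-ethoxy-5-lavandulyl-6-oxo-5-prenyl-2-[(triisopropylsilyl)oxy]cyclohexa-1,3-dien-1-yl}-3-phenylpropanoate (C8 epimer of 20) | C=C(C)[C@@H](CC=C(C)C)C[C@@]1(CC=C(C)C)C(=O)C([C@@H](CC(=O)OC(C)(C)C)c2ccccc2)=C(O[Si](C(C)C)(C(C)C)C(C)C)C=C1OCC
F2 | step 9 | ethyl 3-ethoxy-7-methyl-4-[(2S)-5-methyl-2-(prop-1-en-2-yl)hex-4-en-1-yl]octa-3,6-dienoate | C=C(C)[C@@H](CC=C(C)C)CC(CC=C(C)C)=C(OCC)CC(=O)OCC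
F3 | step 9 | potassium 3-ethoxy-7-methyl-4-[(2S)-5-methyl-2-(prop-1-en-2-yl)hex-4-en-1-yl]octa-3,6-dienoate | C=C(C)[C@@H](CC=C(C)C)CC(CC=C(C)C)=C(OCC)CC(=O)[O-].[K+]
F4 | step 9 | 3-ethoxy-7-methyl-4-[(2S)-5-methyl-2-(prop-1-en-2-yl)hex-4-en-1-yl]octa-3,6-dienoyl chloride | C=C(C)[C@@H](CC=C(C)C)CC(CC=C(C)C)=C(OCC)CC(=O)Cl
F5 | step 11 | tert-butyl (3S)-3-[(5S)-2-hydroxy-5-lavandulyl-4,6-dioxo-5-prenylcyclohex-1-en-1-yl]-3-phenylpropanoate | C=C(C)[C@@H](CC=C(C)C)C[C@]1(CC=C(C)C)C(=O)C([C@@H](CC(=O)OC(C)(C)C)c2ccccc2)=C(O)CC1=O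
F6 | step 11 | (2S,3R)-3-{[tert-butyl(dimethyl)silyl]oxy}-2-methylbutanoic acid | CC(C)(C)[Si](C)(C)O[C@H](C)[C@H](C)C(=O)O
F7 | step 11 | tert-butyl (3S)-3-{(5S)-3-[(2S,3R)-3-{[tert-butyl(dimethyl)silyl]oxy}-2-methylbutanoyl]-2,4-dihydroxy-5-lavandulyl-6-oxo-5-prenylcyclohexa-1,3-dien-1-yl}-3-phenylpropanoate | C=C(C)[C@@H](CC=C(C)C)C[C@]1(CC=C(C)C)C(=O)C([C@@H](CC(=O)OC(C)(C)C)c2ccccc2)=C(O)C(C(=O)[C@@H](C)[C@@H](C)O[Si](C)(C)C(C)(C)C)=C1O
F8 | step 11 | tert-butyl (3S)-3-{(5S)-2,4-dihydroxy-3-[(2S,3R)-3-hydroxy-2-methylbutanoyl]-5-lavandulyl-6-oxo-5-prenylcyclohexa-1,3-dien-1-yl}-3-phenylpropanoate | C=C(C)[C@@H](CC=C(C)C)C[C@]1(CC=C(C)C)C(=O)C([C@@H](CC(=O)OC(C)(C)C)c2ccccc2)=C(O)C(C(=O)[C@@H](C)[C@@H](C)O)=C1O
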